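**Plan**
- The target is cut at the bond between the linking CH2 and cyclopentane C1′ and, after the tertiary oxygen is formally tied back to the enol carbon C5 of the six-membered ring, at the O–C2′(CH3) bond.
- The enabling feature is the array ring C4–CH2–C1′H–C2′(CH3)–O with the oxygen cis to the CH2: together with the enol carbon C5 it is a latent dihydropyran, the imprint of a 2-methylene-1,3-dione adding across a trisubstituted cyclopentene.
- Forward, (S)-limonene is ring-contracted to the cyclopentene (ozonolysis, aldol condensation, decarbonylation). Its isopropenyl group is first stored as a primary bromide, because a free 1,1-disubstituted alkene would be the more accessible 2π partner.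
- The trione comes from 2-methylphloroglucinol by acylation and dearomatising prenylation. A Knoevenagel/oxa-(4+2) cascade with formaldehyde joins the halves and closes the only new ring; dehydrobromination and hydroxide opening of the vinylogous ester finish the route.
- Stereochemistry: C5′ comes from limonene, C1′ and C2′ from the cis, anti-selective cycloaddition, the acyl centre from (R)-2-methylbutanoic acid, and ring C6 from separation of epimers.

Key step: step 9

Remark: dearomatising prenylation cannot control the quaternary ring carbon; it is assumed that the two C6 epimers of 14 can be separated on a chiral stationary phase and that the C6 configuration is then assigned by X-ray or ECD analysis.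

**Step 1**
Reactants: 1 (S)-(−)-limonene
Product: 3 (2RS)-2-[(1S)-4-methylcyclohex-3-en-1-yl]propan-1-ol, via alkylborane 2 (not isolated)
Conditions: 9-BBN, THF, 0 °C → rt; then NaOH (aq.), H2O2, 0 °C → rt
Reagents that add atoms: hydrogen peroxide, OO
Why: Hydroboration–oxidation, in which 9-BBN adds anti-Markovnikov to the unhindered 1,1-disubstituted alkene much faster than to the trisubstituted ring alkene; the new side-chain centre forms without control and is removed in step 10, and the ring stereocentre is untouched.

**Step 2**
Reactants: 3 (2RS)-2-[(1S)-4-methylcyclohex-3-en-1-yl]propan-1-ol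
Product: 4 (4S)-4-[(2RS)-1-bromopropan-2-yl]-1-methylcyclohex-1-ene
Conditions: CBr4, PPh3, CH2Cl2, 0 °C
Reagents that add atoms: carbon tetrabromide, BrC(Br)(Br)Br
Why: Appel reaction of a primary alcohol under neutral conditions that leave the ring alkene alone.

**Step 3**
Reactants: 4 (4S)-4-[(2RS)-1-bromopropan-2-yl]-1-methylcyclohex-1-ene
Product: 6 (3S)-3-[(2RS)-1-bromopropan-2-yl]-6-oxoheptanal, via ozonide 5 (not isolated)
Conditions: O3, CH2Cl2, −78 °C; then Me2S, −78 °C → rt
Reagents that add atoms: ozone, [O-][O+]=O
Why: Ozonolysis with reductive work-up of the only C=C left in the molecule, to which the alkyl bromide is inert.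

**Step 4**
Reactants: 6 (3S)-3-[(2RS)-1-bromopropan-2-yl]-6-oxoheptanal
Product: 7 (5R)-5-[(2RS)-1-bromopropan-2-yl]-2-methylcyclopent-1-ene-1-carbaldehyde
Conditions: piperidine (cat.), AcOH (cat.), toluene, reflux, Dean–Stark
Reagents that add atoms: none
Why: Intramolecular aldol condensation through the aldehyde enamine, which attacks the methyl ketone to close the five-membered ring as for the isopropenyl analogue derived from limonene; the ring stereocentre is not enolisable in the product.

**Step 5**
Reactants: 7 (5R)-5-[(2RS)-1-bromopropan-2-yl]-2-methylcyclopent-1-ene-1-carbaldehyde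
Product: 8 (3S)-3-[(2RS)-1-bromopropan-2-yl]-1-methylcyclopent-1-ene
Conditions: RhCl(PPh3)3 (1.1 equiv), toluene, 110 °C
Reagents that add atoms: none
Why: Tsuji–Wilkinson decarbonylation of an α,β-unsaturated aldehyde (C–H insertion, CO extrusion, reductive elimination of the vinyl C–H), which keeps the double bond in place and so gives the trisubstituted alkene with its CH next to the stereocentre.

**Step 6**
Reactants: 9 (R)-2-methylbutanoic acid; 10 2-methylphloroglucinol
Product: 12 (2R)-2-methyl-1-(2,4,6-trihydroxy-3-methylphenyl)butan-1-one, via acid chloride 11 (not isolated)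
Conditions: (COCl)2, DMF (cat.), CH2Cl2, 0 °C → rt, evaporate; then 10, AlCl3, CH2Cl2–PhNO2, 0 °C → rt
Reagents that add atoms: none
Why: Friedel–Crafts C-acylation of a phloroglucinol whose two free ring positions are equivalent, run at low temperature so that the α-stereocentre of the acyl chloride is not enolised.

**Step 7**
Reactants: 12 (2R)-2-methyl-1-(2,4,6-trihydroxy-3-methylphenyl)butan-1-one; 13 prenyl bromide
Product: 14 (6RS)-3,5-dihydroxy-6-methyl-6-(3-methylbut-2-en-1-yl)-2-[(2R)-2-methylbutanoyl]cyclohexa-2,4-dien-1-one (enolised trione, both C6 epimers)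
Conditions: NaOMe, MeOH, 0 °C; 13 (1.0 equiv), 0 °C → rt
Reagents that add atoms: none
Why: Alkylative dearomatisation in which the phenolate is C-alkylated at the methyl-bearing, most electron-rich ring carbon (the preference behind gem-dialkylation of alkylated acylphloroglucinols); the quaternary carbon forms without facial control, so both epimers are expected in similar amounts.

**Step 8**
Reactants: 14 enolised trione, both C6 epimers
Product: 15 (6R)-3,5-dihydroxy-6-methyl-6-(3-methylbut-2-en-1-yl)-2-[(2R)-2-methylbutanoyl]cyclohexa-2,4-dien-1-one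
Conditions: preparative HPLC, amylose-based chiral stationary phase, hexane–i-PrOH (0.1% TFA)
Reagents that add atoms: none
Why: Physical separation of two diastereomers that differ only at C6, which is how this centre is fixed; no bond is made or broken.

**Step 9**
Reactants: 15 (6R)-enolised trione; 8 (3S)-3-[(2RS)-1-bromopropan-2-yl]-1-methylcyclopent-1-ene
Product: 17 (1S,3aS,5R,9aR)-1-[(2RS)-1-bromopropan-2-yl]-8-hydroxy-3a,5-dimethyl-5-(3-methylbut-2-en-1-yl)-7-[(2R)-2-methylbutanoyl]-1,2,3,3a,9,9a-hexahydrocyclopenta[b]chromen-6(5H)-one, via methylene trione 16 (not isolated)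
Conditions: (CH2O)n, NaOAc, AcOH, 80 °C; 8 (3 equiv), 15 added slowly
Reagents that add atoms: formaldehyde as paraformaldehyde, C=O
Why: Knoevenagel condensation of the acidic ring CH of 15 with formaldehyde gives the 2-methylene trione 16, an electron-poor 1-oxadiene that cannot aromatise because C6 is quaternary, and 16 adds to the ring alkene of 8 in a concerted, asynchronous inverse-electron-demand oxa-(4+2) cycloaddition. The closest known reaction type is the domino Knoevenagel/hetero-Diels–Alder reaction of quinone-methide-like methylene triones from dearomatised acylphloroglucinols with terpene alkenes. The dihydropyran is closed by this intermolecular (4+2) cycloaddition, suprafacial on the alkene, so the new C–C and C–O bonds are cis and the five/six ring fusion is cis. Both new stereocentres (C3a and C9a) are controlled by the allylic stereocentre of 8, because the oxadiene approaches the ring face opposite the 1-bromopropan-2-yl group, which sits next to the carbon that receives the CH2. Regioselectivity (CH2 to the alkene CH, O to the methyl-bearing carbon) follows from the polarised transition state with positive charge building at the tertiary carbon, and the non-chelated carbonyl next to C6 serves as the heteroatom so that the enol–acyl hydrogen bond survives (the other chroman would open to the same alcohol). Chemoselectivity for the ring alkene is secured because the isopropenyl group is stored as a saturated bromide, while methylene-bis-trione formation and cycloaddition to the prenyl group of a second trione are held down by adding 15 slowly to excess 8.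

**Step 10**
Reactants: 17 bromo chroman
Product: 18 (1S,3aS,5R,9aR)-8-hydroxy-3a,5-dimethyl-5-(3-methylbut-2-en-1-yl)-7-[(2R)-2-methylbutanoyl]-1-(prop-1-en-2-yl)-1,2,3,3a,9,9a-hexahydrocyclopenta[b]chromen-6(5H)-one
Conditions: KOtBu (3 equiv), THF, 0 °C → rt
Reagents that add atoms: none
Why: E2 dehydrobromination of a β-branched primary bromide whose only β-hydrogen is the side-chain methine, so both side-chain epimers converge on the isopropenyl group with no regioisomer; the first equivalent of base only forms the unreactive enolate.

**Step 11**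
Reactants: 18 isopropenyl chroman
Product: 19 (6R)-3,5-dihydroxy-4-{[(1R,2S,5S)-2-hydroxy-2-methyl-5-(prop-1-en-2-yl)cyclopentyl]methyl}-6-methyl-6-(3-methylbut-2-en-1-yl)-2-[(2R)-2-methylbutanoyl]cyclohexa-2,4-dien-1-one
Conditions: KOH (aq.), DMSO, 60 °C; then cold 1 M HCl to pH 3
Reagents that add atoms: hydroxide from aqueous potassium hydroxide, [K+].[OH-]
Why: Saponification of the cyclic vinylogous ester by addition–elimination, in which hydroxide adds to the enol-ether carbon C4a and the tertiary alkoxide is expelled, so only the vinyl C–O bond breaks and the carbinol carbon keeps its configuration; formation of the trione dianion drives the opening.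

**Compound list**
1 | (S)-(−)-limonene, (4S)-1-methyl-4-(prop-1-en-2-yl)cyclohex-1-ene | C=C(C)[C@H]1CCC(C)=CC1 | starting material
2 | 9-{2-[(1S)-4-methylcyclohex-3-en-1-yl]propyl}-9-borabicyclo[3.3.1]nonane | CC(CB1C2CCCC1CCC2)[C@H]1CCC(C)=CC1 | intermediate (not isolated)
3 | (2RS)-2-[(1S)-4-methylcyclohex-3-en-1-yl]propan-1-ol | OCC(C)[C@H]1CCC(C)=CC1 | intermediate
4 | (4S)-4-[(2RS)-1-bromopropan-2-yl]-1-methylcyclohex-1-ene | BrCC(C)[C@H]1CCC(C)=CC1 | intermediate
5 | secondary ozonide of 4 (7,8,9-trioxabicyclo[4.2.1]nonane core) | BrCC(C)[C@H]1CCC2(C)OOC(C1)O2 | intermediate (not isolated)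
6 | (3S)-3-[(2RS)-1-bromopropan-2-yl]-6-oxoheptanal | BrCC(C)[C@H](CC=O)CCC(C)=O | intermediate
7 | (5R)-5-[(2RS)-1-bromopropan-2-yl]-2-methylcyclopent-1-ene-1-carbaldehyde | BrCC(C)[C@H]1CCC(C)=C1C=O | intermediate
8 | (3S)-3-[(2RS)-1-bromopropan-2-yl]-1-methylcyclopent-1-ene | BrCC(C)[C@H]1CCC(C)=C1 | intermediate
9 | (R)-2-methylbutanoic acid | CC[C@@H](C)C(=O)O | starting material
10 | 2-methylphloroglucinol | Cc1c(O)cc(O)cc1O | starting material
11 | (R)-2-methylbutanoyl chloride | CC[C@@H](C)C(=O)Cl | intermediate (not isolated)
12 | (2R)-2-methyl-1-(2,4,6-trihydroxy-3-methylphenyl)butan-1-one | CC[C@@H](C)C(=O)c1c(O)cc(O)c(C)c1O | intermediate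
13 | prenyl bromide, 1-bromo-3-methylbut-2-ene | CC(C)=CCBr | starting material
14 | (6RS)-3,5-dihydroxy-6-methyl-6-(3-methylbut-2-en-1-yl)-2-[(2R)-2-methylbutanoyl]cyclohexa-2,4-dien-1-one | C1=C(O)C(C)(CC=C(C)C)C(=O)C(C(=O)[C@H](C)CC)=C1O | intermediate
15 | (6R)-3,5-dihydroxy-6-methyl-6-(3-methylbut-2-en-1-yl)-2-[(2R)-2-methylbutanoyl]cyclohexa-2,4-dien-1-one | C1=C(O)[C@@](C)(CC=C(C)C)C(=O)C(C(=O)[C@H](C)CC)=C1O | intermediate
16 | (6R)-3-hydroxy-6-methyl-4-methylidene-6-(3-methylbut-2-en-1-yl)-2-[(2R)-2-methylbutanoyl]cyclohex-2-ene-1,5-dione | C=C1C(=O)[C@@](C)(CC=C(C)C)C(=O)C(C(=O)[C@H](C)CC)=C1O | intermediate (not isolated)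
17 | (1S,3aS,5R,9aR)-1-[(2RS)-1-bromopropan-2-yl]-8-hydroxy-3a,5-dimethyl-5-(3-methylbut-2-en-1-yl)-7-[(2R)-2-methylbutanoyl]-1,2,3,3a,9,9a-hexahydrocyclopenta[b]chromen-6(5H)-one | BrCC(C)[C@H]1CC[C@](C)(O2)[C@@H]1CC1=C2[C@@](C)(CC=C(C)C)C(=O)C(C(=O)[C@H](C)CC)=C1O | intermediate
18 | (1S,3aS,5R,9aR)-8-hydroxy-3a,5-dimethyl-5-(3-methylbut-2-en-1-yl)-7-[(2R)-2-methylbutanoyl]-1-(prop-1-en-2-yl)-1,2,3,3a,9,9a-hexahydrocyclopenta[b]chromen-6(5H)-one | C=C(C)[C@H]1CC[C@](C)(O2)[C@@H]1CC1=C2[C@@](C)(CC=C(C)C)C(=O)C(C(=O)[C@H](C)CC)=C1O | intermediate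
19 | (6R)-3,5-dihydroxy-4-{[(1R,2S,5S)-2-hydroxy-2-methyl-5-(prop-1-en-2-yl)cyclopentyl]methyl}-6-methyl-6-(3-methylbut-2-en-1-yl)-2-[(2R)-2-methylbutanoyl]cyclohexa-2,4-dien-1-one | C=C(C)[C@H]1CC[C@](C)(O)[C@@H]1CC1=C(O)[C@@](C)(CC=C(C)C)C(=O)C(C(=O)[C@H](C)CC)=C1O | target

**Step count and risks**
Total step count: 11 (the separation in step 8 is counted). Longest linear sequence: 8 steps from (S)-limonene (steps 1–5 and 9–11).

Steps most likely to fail:

Step 11. Hydroxide addition to the hindered enol-ether carbon of an already anionic substrate may be too slow. Retro-Claisen cleavage of the trione ring or epimerisation next to the acyl carbonyl could then win, and an acidic work-up could ionise the tertiary C–O bond. The fallback avoids ever binding the tertiary oxygen to the ring; it sets out from keto aldehyde 6 and trione 15. A proline-catalysed intramolecular aldol addition of 6 under equilibrating conditions should give (1R,2S,5S)-5-[(2RS)-1-bromopropan-2-yl]-2-hydroxy-2-methylcyclopentane-1-carbaldehyde F1, with the formyl group trans to both neighbouring carbon substituents. Three-component reductive alkylation of 15 with F1 and Hantzsch ester under proline catalysis (Knoevenagel condensation, then transfer hydrogenation of the alkylidene trione) should give the 1-bromopropan-2-yl analogue of the target F2. Dehydrobromination with KOtBu as in step 10 then returns to the route at 19.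

Step 9. The transient methylene trione may be lost to Michael addition of unreacted trione or to cycloaddition with the prenyl group of a second molecule before it finds the hindered ring alkene, and the facial preference may be incomplete. The fallback moves the cycloaddition to the aromatic stage and sets out from aryl ketone 12 and cyclopentene 8. Heating these with paraformaldehyde in NaOAc/AcOH generates the ortho-quinone methide of the acylphloroglucinol at its free ring position, and the same oxa-(4+2) addition should give the aromatic chroman (1S,3aS,9aR)-1-[(2RS)-1-bromopropan-2-yl]-6,8-dihydroxy-3a,5-dimethyl-7-[(2R)-2-methylbutanoyl]-1,2,3,3a,9,9a-hexahydrocyclopenta[b]chromene F3. Alkylative dearomatisation of F3 with prenyl bromide 13 and base at the methyl-bearing carbon, the only ring carbon left to alkylate, gives 17 and its C5 epimer. These should separate on silica because the quaternary centre now sits on the rigid tricycle, and the route is rejoined at 17.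

Step 7. C-alkylation may go to the unsubstituted ring carbon, with rearomatisation, or to oxygen instead of the methyl-bearing carbon. The fallback blocks the free position and sets out from 12. Bromination with NBS gives (2R)-1-(3-bromo-2,4,6-trihydroxy-5-methylphenyl)-2-methylbutan-1-one F4. Dearomatising prenylation with 13 and NaOMe, now possible only at the methyl-bearing carbon, gives (6RS)-4-bromo-3,5-dihydroxy-6-methyl-6-(3-methylbut-2-en-1-yl)-2-[(2R)-2-methylbutanoyl]cyclohexa-2,4-dien-1-one F5. Reductive removal of the enolic bromine with Zn in AcOH returns to the route at 14.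

**Further compounds**
F1 | step 11 | (1R,2S,5S)-5-[(2RS)-1-bromopropan-2-yl]-2-hydroxy-2-methylcyclopentane-1-carbaldehyde | BrCC(C)[C@H]1CC[C@](C)(O)[C@@H]1C=O
F2 | step 11 | (6R)-4-({(1R,2S,5S)-5-[(2RS)-1-bromopropan-2-yl]-2-hydroxy-2-methylcyclopentyl}methyl)-3,5-dihydroxy-6-methyl-6-(3-methylbut-2-en-1-yl)-2-[(2R)-2-methylbutanoyl]cyclohexa-2,4-dien-1-one | BrCC(C)[C@H]1CC[C@](C)(O)[C@@H]1CC1=C(O)[C@@](C)(CC=C(C)C)C(=O)C(C(=O)[C@H](C)CC)=C1O
F3 | step 9 | (1S,3aS,9aR)-1-[(2RS)-1-bromopropan-2-yl]-6,8-dihydroxy-3a,5-dimethyl-7-[(2R)-2-methylbutanoyl]-1,2,3,3a,9,9a-hexahydrocyclopenta[b]chromene | BrCC(C)[C@H]1CC[C@](C)(O2)[C@@H]1Cc1c2c(C)c(O)c(C(=O)[C@H](C)CC)c1O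
F4 | step 7 | (2R)-1-(3-bromo-2,4,6-trihydroxy-5-methylphenyl)-2-methylbutan-1-one | CC[C@@H](C)C(=O)c1c(O)c(Br)c(O)c(C)c1O
F5 | step 7 | (6RS)-4-bromo-3,5-dihydroxy-6-methyl-6-(3-methylbut-2-en-1-yl)-2-[(2R)-2-methylbutanoyl]cyclohexa-2,4-dien-1-one | BrC1=C(O)C(C)(CC=C(C)C)C(=O)C(C(=O)[C@H](C)CC)=C1O
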